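## Retrosynthetic overview

- Open the furan of 11 at O–C2 (5-endo-dig closure) and at the aryl–alkyne bond (Sonogashira). This gives bromophenol 2 and the 5-alkynyl-dihydropyran 8.
- Open the dihydropyran of 8 at O1–C2 and C3–C4 (retro inverse-demand oxa-Diels–Alder). This gives (E)-coniferyl acetate 7 and the 2-alkynylacrolein 4. The E-alkene sets the trans relation and a chiral Brønsted acid sets the absolute configuration.
- Ring order: dihydropyran first, furan second, both in one flask from three components, without protecting groups. Both benzene rings are bought.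
- 2 comes from bromohydroquinone by C-acylation. 4 comes from silyl enyne 3 by allylic oxidation. 7 comes from isoeugenol and butenediol diacetate by cross-metathesis.

Assumption: the (R)-configured acid is taken to give the (2R,3S) adduct. If the sense of induction is opposite, its (S)-enantiomer is used and nothing else changes.

## Route

**Step 1**
Reactants: 1 bromohydroquinone (2-bromobenzene-1,4-diol)
Product: 2 1-(4-bromo-2,5-dihydroxyphenyl)ethan-1-one
Conditions: AcOH, BF3·OEt2 (3 equiv), 90 °C; then H2O, 60 °C
Reagents that add atoms: acetic acid CC(=O)O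
Why: BF3-mediated Friedel–Crafts/Fries C-acylation goes ortho to a hydroxyl, and of the open positions only C5 is para to bromine (C6 is meta to it, C3 is flanked by Br and OH), so the chelated 4-bromo-2,5-dihydroxy ketone forms; no stereocentre.

**Step 2**
Reactants: 3 trimethyl(3-methylbut-3-en-1-yn-1-yl)silane
Product: 4 2-[(trimethylsilyl)ethynyl]prop-2-enal
Conditions: SeO2 (1.1 equiv), BHT (cat.), 1,4-dioxane, 70 °C; kept cold in PhMe and used within a day
Reagents that add atoms: selenium dioxide O=[Se]=O
Why: Riley allylic oxidation (ene reaction, then [2,3]-shift) takes the only allylic C–H position, the methyl group, through the alcohol to the conjugated aldehyde, and the silyl-capped alkyne has no propargylic hydrogen to compete.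

**Step 3**
Reactants: 5 isoeugenol (2-methoxy-4-[(E)-prop-1-enyl]phenol); 6 (Z)-but-2-ene-1,4-diyl diacetate (2 equiv)
Product: 7 (E)-coniferyl acetate, (E)-3-(4-hydroxy-3-methoxyphenyl)prop-2-en-1-yl acetate
Conditions: Hoveyda–Grubbs II (2 mol%), CH2Cl2, 40 °C
Reagents that add atoms: none
Why: Olefin cross-metathesis of a β-methylstyrene with a symmetrical allylic diacetate tolerates the free phenol, gives the styrenyl product as the E isomer under thermodynamic control (so E/Z mixtures of 5 can be used), and delivers the acetate already on the primary oxygen.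

**Step 4**
Reactants: 7 (E)-coniferyl acetate; 4 2-[(trimethylsilyl)ethynyl]prop-2-enal (1.2 equiv); 2 1-(4-bromo-2,5-dihydroxyphenyl)ethan-1-one (1.1 equiv)
Product: 11 propolis-benzofuran A, via silylalkynyl dihydropyran 8 (not isolated), via ethynyl dihydropyran 9 (not isolated), via alkynylphenol 10 (not isolated)
Conditions: (R)-TRIP N-triflylphosphoramide (5 mol%), 4 Å MS, PhMe/CH2Cl2, −60 to −30 °C; Et3N; then in the same flask 2, PdCl2(PhCN)2 (3 mol%), [tBu3PH]BF4 (6 mol%), CuI (5 mol%), CsF (2.5 equiv), DMF, Ar, 45 °C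
Reagents that add atoms: none
Why: Proposed new method: the strong chiral acid hydrogen-bonds the formyl oxygen of 4 (LUMO lowering, as in N-triflylphosphoramide-catalysed Diels–Alder reactions of vinyl ketones) while its basic P=O/S=O site holds the para-phenol of 7 (HOMO raising, as in the phosphoric-acid Povarov reaction of isoeugenol), so the β-carbon of 7 bonds to the CH2 terminus of 4 and the carbonyl oxygen closes on the quinone-methide-like benzylic carbon in an asynchronous inverse-electron-demand oxa-Diels–Alder reaction (closest known type: Brønsted-acid oxa-[4+2] of o-quinone methides with styrenes); suprafacial addition to the E-alkene fixes the 2,3-trans relation and the catalyst's choice of alkene face fixes (2R,3S), after which known chemistry finishes in the same flask (fluoride desilylation, Sonogashira coupling with the acetyl-activated bromide 2, Cu/base 5-endo-dig heteroannulation of the push–pull alkyne) without touching C2 or C3.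

## Compound list

| No. | Name | SMILES | Role |
|---|---|---|---|
| 1 | bromohydroquinone | Oc1ccc(O)c(Br)c1 | starting material |
| 2 | 1-(4-bromo-2,5-dihydroxyphenyl)ethan-1-one | CC(=O)c1cc(O)c(Br)cc1O | intermediate |
| 3 | trimethyl(3-methylbut-3-en-1-yn-1-yl)silane | CC(=C)C#C[Si](C)(C)C | starting material |
| 4 | 2-[(trimethylsilyl)ethynyl]prop-2-enal | C=C(C=O)C#C[Si](C)(C)C | intermediate |
| 5 | (E)-isoeugenol | C/C=C/c1ccc(O)c(OC)c1 | starting material |
| 6 | (Z)-but-2-ene-1,4-diyl diacetate | CC(=O)OC/C=C\COC(C)=O | starting material |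
| 7 | (E)-coniferyl acetate | CC(=O)OC/C=C/c1ccc(O)c(OC)c1 | intermediate |
| 8 | [(2R,3S)-2-(4-hydroxy-3-methoxyphenyl)-5-[(trimethylsilyl)ethynyl]-3,4-dihydro-2H-pyran-3-yl]methyl acetate | COc1cc([C@@H]2OC=C(C#C[Si](C)(C)C)C[C@H]2COC(C)=O)ccc1O | intermediate |
| 9 | [(2R,3S)-5-ethynyl-2-(4-hydroxy-3-methoxyphenyl)-3,4-dihydro-2H-pyran-3-yl]methyl acetate | COc1cc([C@@H]2OC=C(C#C)C[C@H]2COC(C)=O)ccc1O | intermediate |
| 10 | [(2R,3S)-5-[(4-acetyl-2,5-dihydroxyphenyl)ethynyl]-2-(4-hydroxy-3-methoxyphenyl)-3,4-dihydro-2H-pyran-3-yl]methyl acetate | COc1cc([C@@H]2OC=C(C#Cc3cc(O)c(C(C)=O)cc3O)C[C@H]2COC(C)=O)ccc1O | intermediate |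
| 11 | propolis-benzofuran A, [(2R,3S)-5-(6-acetyl-5-hydroxy-1-benzofuran-2-yl)-2-(4-hydroxy-3-methoxyphenyl)-3,4-dihydro-2H-pyran-3-yl]methyl acetate | COc1cc([C@@H]2OC=C(c3cc4cc(O)c(C(C)=O)cc4o3)C[C@H]2COC(C)=O)ccc1O | target |

Total step count: 4. Longest linear sequence: 2 (for example 1 → 2 → 11).

## Steps most likely to fail

**Step 4.**
- The cycloaddition is new, so its rate and ee are unknown.
- 7 can ionise to a vinylogous quinone methide under acid.
- Any 7 left over would feed Pd π-allyl chemistry in the second stage.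
- Fluoride can open the p-hydroxybenzyl enol ether.
- Fallback: set the stereochemistry by resolution instead of catalysis. It sets out from 4 and 7. Eu(fod)3 (5 mol%) in toluene at 60 °C gives racemic trans-[2-(4-hydroxy-3-methoxyphenyl)-5-[(trimethylsilyl)ethynyl]-3,4-dihydro-2H-pyran-3-yl]methyl acetate F1. A screened lipase (lipase PS, n-butanol, MTBE) cleaves the primary acetate of the (2S,3R) enantiomer only. This gives [(2S,3R)-2-(4-hydroxy-3-methoxyphenyl)-5-[(trimethylsilyl)ethynyl]-3,4-dihydro-2H-pyran-3-yl]methanol F2. The untouched (2R,3S)-acetate is separated by chromatography. The fallback comes back to the route at 8, which then goes through the Pd/Cu stage as a step of its own.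

**Step 2.**
- The yield of the oxidation is likely to be moderate.
- 4 may dimerise by hetero-Diels–Alder reaction or polymerise.
- Fallback: install the alkyne after the ring. It sets out from 7. Commercial 2-bromoacrolein (C=C(Br)C=O) replaces 4 as the heterodiene under the same chiral acid. This gives [(2R,3S)-5-bromo-2-(4-hydroxy-3-methoxyphenyl)-3,4-dihydro-2H-pyran-3-yl]methyl acetate F3. Sonogashira coupling of this β-bromo enol ether with ethynyltrimethylsilane (PdCl2(PPh3)2, CuI, Et3N, 50 °C) comes back to the route at 8.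

**Step 1.**
- The risks are regiochemistry and bromine loss under hot Lewis acid.
- Fallback: acylate the diether, whose para-to-bromine selectivity is established, then deprotect. It sets out from 1. MeI/K2CO3 in acetone gives 2-bromo-1,4-dimethoxybenzene F4. AcCl/AlCl3 in CH2Cl2 at 0 °C gives 1-(4-bromo-2,5-dimethoxyphenyl)ethan-1-one F5. BBr3 in CH2Cl2 (−78 °C to rt) comes back to the route at 2.

## Further compounds

F1 | step 4 | racemic trans-[2-(4-hydroxy-3-methoxyphenyl)-5-[(trimethylsilyl)ethynyl]-3,4-dihydro-2H-pyran-3-yl]methyl acetate | COc1cc([C@@H]2OC=C(C#C[Si](C)(C)C)C[C@H]2COC(C)=O)ccc1O.COc1cc([C@H]2OC=C(C#C[Si](C)(C)C)C[C@@H]2COC(C)=O)ccc1O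
F2 | step 4 | [(2S,3R)-2-(4-hydroxy-3-methoxyphenyl)-5-[(trimethylsilyl)ethynyl]-3,4-dihydro-2H-pyran-3-yl]methanol | COc1cc([C@H]2OC=C(C#C[Si](C)(C)C)C[C@@H]2CO)ccc1O
F3 | step 2 | [(2R,3S)-5-bromo-2-(4-hydroxy-3-methoxyphenyl)-3,4-dihydro-2H-pyran-3-yl]methyl acetate | COc1cc([C@@H]2OC=C(Br)C[C@H]2COC(C)=O)ccc1O
F4 | step 1 | 2-bromo-1,4-dimethoxybenzene | COc1ccc(OC)c(Br)c1
F5 | step 1 | 1-(4-bromo-2,5-dimethoxyphenyl)ethan-1-one | CC(=O)c1cc(OC)c(Br)cc1OC
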